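Numbering (germacrane): C1 = furanone enol-ether carbon, C2 = furanone CH, C3 = ketone, C4 = quaternary carbon (methyl C15), C5 = ylidene CH, C6/C7/C11/C12 = butenolide carbons (C12 = C=O), C8 = carbinol, C9 = CH2, C10 = CHMe (C14), C13 = CH2OAc.
Retrosynthesis: the C8 ester and the C13 acetate come off first. C1=C2 and O–C4 are then cut together, which opens the 3(2H)-furanone and the ten-membered carbocycle at once. Sulfur is placed between C1 and C2 (eleven-membered thiolactone), and the ylidene-butenolide is traced back to a 2,3,4-trisubstituted furan.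
Enabling feature: the ring O–C1=C2–C3(=O)–C4 is the cyclised enol of a C1/C3 1,3-diketone. C4 is also the beta carbon of the enone C4=C5–C6=O that lies hidden in the enol-lactone unit C5=C6–O of the butenolide ring, so a diketone enolate generated next to that enone can close on C4.
Forward: Feist–Benary furan; acylation by a chiral zinc homoenolate; CBS reduction; Z-selective olefination (C4=C5); chloromethyl ketone (C2); NaSH stitching to the thiolactone; singlet-oxygen unmasking of the furan. Sulfide contraction/oxa-Michael addition/enol-lactonisation then builds carbocycle, furanone and ylidene-butenolide in one flask. The esters go on last.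
Stereochemistry: C10 comes from the commercial (R)-zinc reagent and C8 from catalyst-controlled reduction. C4 is set in the key step by the C8/C10-biased macrocycle. The Z-C4=C5 bond comes from Still–Gennari olefination, the Z side chain from a butenolide ring, and the E-ylidene from ring constraint.

Key step: step 12

Remark: TBS = tert-butyldimethylsilyl; the five building blocks named as starting materials are taken to be catalogue compounds, and the lactol carbon C6 of the hydroxybutenolides is left undefined because it ends as an sp2 carbon.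

Step 1
Reactants: 1 methyl 4,4-dimethoxy-3-oxobutanoate; 2 1,3-dichloroacetone
Product: 3 methyl 4-(chloromethyl)-2-(dimethoxymethyl)furan-3-carboxylate
Conditions: pyridine, 50 °C
Reagents that add atoms: none
Why: Feist–Benary furan synthesis: aldol addition of the active methylene to the ketone of 2, O-alkylation of the enol by one CH2Cl arm and loss of water put C5 (acetal), C8 (ester) and C13 (CH2Cl) on adjacent ring carbons and leave C12 as CH.

Step 2
Reactants: 3 methyl 4-(chloromethyl)-2-(dimethoxymethyl)furan-3-carboxylate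
Product: 6 4-(TBSO-methyl)-2-(dimethoxymethyl)furan-3-carboxylic acid, via lithium hydroxy carboxylate 4 (not isolated), via bis-silyl compound 5 (not isolated)
Conditions: LiOH, THF–H2O, 50 °C; evaporate; TBSCl, imidazole, DMF, rt; K2CO3 (cat.), MeOH–H2O, 0 °C; citric acid to pH 5
Reagents that add atoms: lithium hydroxide, [Li+].[OH-]; tert-butyldimethylsilyl chloride, CC(C)(C)[Si](C)(C)Cl
Why: Saponification together with SN2 hydrolysis of the furylmethyl chloride, exhaustive silylation and selective solvolysis of the labile silyl ester give the protected acid, while the acetal stays under basic or near-neutral conditions throughout.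

Step 3
Reactants: 6 4-(TBSO-methyl)-2-(dimethoxymethyl)furan-3-carboxylic acid; 7 (R)-(3-methoxy-2-methyl-3-oxopropyl)zinc bromide
Product: 9 methyl (2S)-4-[4-(TBSO-methyl)-2-(dimethoxymethyl)furan-3-yl]-2-methyl-4-oxobutanoate, via acid chloride 8 (not isolated)
Conditions: 1-chloro-N,N,2-trimethylprop-1-en-1-amine, CH2Cl2, 0 °C; then 7 (THF solution), Pd(PPh3)4 (5 mol %), THF, 0 °C to rt
Reagents that add atoms: none
Why: Negishi acylation: neutral formation of the acid chloride, oxidative addition of zerovalent palladium, transmetalation from the ester-tolerant alkylzinc and reductive elimination give the C8 ketone, and the C10 stereocentre is carried over unchanged from 7.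

Step 4
Reactants: 9 methyl (2S)-4-[4-(TBSO-methyl)-2-(dimethoxymethyl)furan-3-yl]-2-methyl-4-oxobutanoate
Product: 11 (3S,5S)-5-[4-(TBSO-methyl)-2-(dimethoxymethyl)furan-3-yl]-3-methyloxolan-2-one, via hydroxy ester 10 (not isolated)
Conditions: (R)-2-methyl-CBS-oxazaborolidine (20 mol %), BH3·SMe2, THF, −20 °C; MeOH; then DBU (cat.), toluene, rt
Reagents that add atoms: none
Why: Corey–Bakshi–Shibata reduction: the (R)-oxazaborolidine binds the ketone with the large furyl group away from its B-methyl group and delivers hydride to one face, which sets C8 as S by catalyst control, and the gamma-hydroxy ester then closes to the cis-lactone.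

Step 5
Reactants: 11 (3S,5S)-5-[4-(TBSO-methyl)-2-(dimethoxymethyl)furan-3-yl]-3-methyloxolan-2-one
Product: 14 (2S,4S)-4-(TBSO)-4-[4-(TBSO-methyl)-2-(dimethoxymethyl)furan-3-yl]-2-methylbutanoic acid, via lithium hydroxy carboxylate 12 (not isolated), via silyl ester 13 (not isolated)
Conditions: LiOH, THF–H2O, rt; evaporate; TBSCl, imidazole, DMAP (cat.), DMF, 45 °C; K2CO3 (cat.), MeOH–H2O, 0 °C; citric acid to pH 5
Reagents that add atoms: lithium hydroxide, [Li+].[OH-]; tert-butyldimethylsilyl chloride, CC(C)(C)[Si](C)(C)Cl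
Why: Lactone saponification, exhaustive silylation and selective cleavage of the silyl ester is the standard conversion of a gamma-lactone into a gamma-silyloxy acid without relactonisation, and no stereocentre is touched.

Step 6
Reactants: 14 (2S,4S)-4-(TBSO)-4-[4-(TBSO-methyl)-2-(dimethoxymethyl)furan-3-yl]-2-methylbutanoic acid
Product: 15 (2S,4S)-4-(TBSO)-4-[4-(TBSO-methyl)-2-formylfuran-3-yl]-2-methylbutanoic acid
Conditions: pyridinium p-toluenesulfonate (cat.), acetone–H2O, rt
Reagents that add atoms: water, O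
Why: Acid-catalysed acetal hydrolysis: the furfural-type dimethyl acetal ionises far more readily than the TBS ethers are cleaved.

Step 7
Reactants: 15 (2S,4S)-4-(TBSO)-4-[4-(TBSO-methyl)-2-formylfuran-3-yl]-2-methylbutanoic acid; 16 ethyl 2-[bis(2,2,2-trifluoroethoxy)phosphoryl]propanoate
Product: 17 (2S,4S)-4-(TBSO)-4-{4-(TBSO-methyl)-2-[(1Z)-3-ethoxy-2-methyl-3-oxoprop-1-en-1-yl]furan-3-yl}-2-methylbutanoic acid
Conditions: KN(SiMe3)2 (2.2 equiv), 18-crown-6, THF, −78 °C
Reagents that add atoms: none
Why: Still–Gennari olefination: fast elimination from the kinetic adduct of the electron-poor phosphonate gives the trisubstituted C4=C5 bond as the Z isomer (C3 cis to C6) that the later ring closure needs, and the potassium carboxylate is a spectator.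

Step 8
Reactants: 17 (2S,4S)-4-(TBSO)-4-{4-(TBSO-methyl)-2-[(1Z)-3-ethoxy-2-methyl-3-oxoprop-1-en-1-yl]furan-3-yl}-2-methylbutanoic acid
Product: 18 (2S,4S)-4-(TBSO)-4-{4-(TBSO-methyl)-2-[(1Z)-4-chloro-2-methyl-3-oxobut-1-en-1-yl]furan-3-yl}-2-methylbutanoic acid
Conditions: ICH2Cl, MeLi·LiBr, THF–Et2O, −78 °C; AcOH quench at −78 °C
Reagents that add atoms: chloroiodomethane, ClCI
Why: Carbenoid homologation of an ester: chloromethyllithium made by iodine–lithium exchange in the presence of the substrate adds to the enoate to give a tetrahedral intermediate that is stable at −78 °C and collapses on quench to the chloromethyl ketone (C2), while the lithium carboxylate is inert and the alkene geometry is untouched.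

Step 9
Reactants: 18 (2S,4S)-4-(TBSO)-4-{4-(TBSO-methyl)-2-[(1Z)-4-chloro-2-methyl-3-oxobut-1-en-1-yl]furan-3-yl}-2-methylbutanoic acid
Product: 19 pentafluorophenyl ester of 18
Conditions: EDC·HCl, C6F5OH, CH2Cl2, 0 °C
Reagents that add atoms: pentafluorophenol, Oc1c(F)c(F)c(F)c(F)c1F
Why: Carbodiimide esterification gives an isolable active ester under base-free conditions that spare the chloroketone and the C10 stereocentre.

Step 10
Reactants: 19 pentafluorophenyl ester of 18
Product: 21 furan-fused eleven-membered (4Z;8S;10S)-thiolactone [ring S–C2–C3(=O)–C4(Me)=C5–C6=C7–C8(OTBS)–C9–C10(Me)–C1(=O)] bearing C13H2OTBS on C11, via alpha-sulfanyl ketone 20 (not isolated)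
Conditions: NaSH (1.0 equiv), i-Pr2NEt, DMF, 1 mM (double syringe-pump addition), 0 °C to rt
Reagents that add atoms: sodium hydrosulfide, [Na+].[SH-]
Why: Sulfide stitching: hydrosulfide displaces the alpha-chloride (SN2) and the thiolate is acylated by the active ester (the reverse order via the thioacid converges on the same ring), and the very high rates of both sulfur reactions allow the dilution that a medium ring needs.

Step 11
Reactants: 21 furan-fused eleven-membered thiolactone
Product: 22 eleven-membered thiolactone in which the furan has become the 6-hydroxy-12,6-butenolide (4Z;8S;10S;C6 epimers)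
Conditions: O2, tetraphenylporphyrin (cat.), visible light, i-Pr2NEt, CH2Cl2, −78 °C
Reagents that add atoms: oxygen, O=O
Why: Furan photooxygenation: [4+2] addition of singlet oxygen and base-induced Kornblum–DeLaMare fragmentation of the endoperoxide, whose only bridgehead hydrogen sits on C12, make C12 the lactone carbonyl and C6 the lactol carbon, while the electron-poor enone and the thioester sulfur are poor partners for singlet oxygen.

Step 12
Reactants: 22 hydroxybutenolide thiolactone
Product: 25 (4S,5E,8S,10S)-8,13-bis(TBSO)-3-oxo-1,4-epoxygermacra-1,5,7(11)-trien-12,6-olide, via ten-membered diketone 23 (not isolated), via furanone lactol 24 (not isolated)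
Conditions: PPh3 (1.5 equiv), LiBr, Et3N, MeCN (5 mM), 55 °C; then Ac2O, DMAP (cat.), 0 °C to rt
Reagents that add atoms: none
Why: Proposed new method: Et3N/LiBr opens the lactol of 22 to the cis-enedione carboxylate and enolises C2 (flanked by C3=O and the acylthio group), the enolate adds to the thioester carbonyl C1 (3-exo-trig) and PPh3 pulls the sulfur out of the resulting thiirane alkoxide, so that the eleven-membered thiolactone contracts by one atom to the ten-membered diketone enolate 23 and C1=C2 is in place. The oxygen on C1 of that enolate then adds to C4 (5-exo-trig oxa-Michael addition to the enone C4=C5–C6=O), which closes the furanone ring and gives 24, and Ac2O finally dehydrates the C6 lactol to the enol lactone, which inside the bicycle can only be the E-ylidene (C4 cis to C7). The closest known reaction types are the Eschenmoser sulfide contraction of S-(2-oxoalkyl) thiocarboxylates to 1,3-diketones, the O-cyclisation of 1,3-diketone enolates onto an electrophilic C4 that gives 2,2-disubstituted 3(2H)-furanones, and transannular oxa-Michael additions to macrocyclic cis-enediones; new is their coupling in one flask on a medium ring. C4 is the only new stereocentre: the Z geometry holds C3 and C6 on the same side, the oxygen can reach C4 only from the alkene face that looks into the ring, and the fold of the C7–C10 bridge that keeps the C8 silyloxy group and the C10 methyl group on the periphery should expose the face that leads to 4S, with the reversibility of the addition before Ac2O is added as a second filter. The step needs enolisation at C2 rather than C10 (secured by the double activation of C2), attack at C4 rather than C5 (after contraction C3 belongs to an electron-rich vinylogous carboxylate, so only the C6 ketone polarises the alkene and C4 is its beta carbon, while 6-endo attack at C5 would be anti-Michael), and sulfur abstraction rather than phosphine addition to the enedione (weakly nucleophilic PPh3, fully substituted C4, hindered C5).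

Step 13
Reactants: 25 (4S,5E,8S,10S)-8,13-bis(TBSO)-3-oxo-1,4-epoxygermacra-1,5,7(11)-trien-12,6-olide
Product: 26 (4S,5E,8S,10S)-8,13-dihydroxy-3-oxo-1,4-epoxygermacra-1,5,7(11)-trien-12,6-olide
Conditions: HF·pyridine, THF, 0 °C to rt
Reagents that add atoms: none
Why: Fluoride-driven cleavage of both silyl ethers under weakly acidic conditions leaves the vinylogous ester and the ylidene-butenolide intact.

Step 14
Reactants: 26 (4S,5E,8S,10S)-8,13-dihydroxy-3-oxo-1,4-epoxygermacra-1,5,7(11)-trien-12,6-olide
Product: 27 (4S,5E,8S,10S)-13-acetoxy-8-hydroxy-3-oxo-1,4-epoxygermacra-1,5,7(11)-trien-12,6-olide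
Conditions: AcCl (1.05 equiv), 2,4,6-collidine, CH2Cl2, −78 °C
Reagents that add atoms: acetyl chloride, CC(=O)Cl
Why: Kinetically selective acylation: the primary allylic C13 hydroxyl reacts much faster than the hindered secondary C8 hydroxyl at low temperature with a weak, non-nucleophilic base.

Step 15
Reactants: 28 4-methylfuran-2(5H)-one
Product: 31 (2Z)-4-(TBSO)-3-methylbut-2-enoic acid, via lithium hydroxy enoate 29 (not isolated), via silyl ester 30 (not isolated)
Conditions: LiOH, THF–H2O, 0 °C to rt; evaporate; TBSCl, imidazole, DMF, rt; K2CO3 (cat.), MeOH–H2O, 0 °C; citric acid to pH 5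
Reagents that add atoms: lithium hydroxide, [Li+].[OH-]; tert-butyldimethylsilyl chloride, CC(C)(C)[Si](C)(C)Cl
Why: Saponification of the butenolide, silylation and selective silyl ester cleavage deliver the acid with the Z geometry that is fixed by the ring of 28.

Step 16
Reactants: 27 (4S,5E,8S,10S)-13-acetoxy-8-hydroxy-3-oxo-1,4-epoxygermacra-1,5,7(11)-trien-12,6-olide; 31 (2Z)-4-(TBSO)-3-methylbut-2-enoic acid
Product: 32 (4S,5E,8S,10S)-13-acetoxy-8-[(2Z)-4-(TBSO)-3-methylbut-2-enoyloxy]-3-oxo-1,4-epoxygermacra-1,5,7(11)-trien-12,6-olide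
Conditions: 2-methyl-6-nitrobenzoic anhydride, DMAP (cat.), Et3N, CH2Cl2, 0 °C
Reagents that add atoms: none
Why: Shiina esterification: the mixed anhydride formed in situ passes the acyl group through DMAP to the hindered C8 hydroxyl with retention at C8, at a temperature low enough to keep the Z-enoate and the allylic acetate intact.

Step 17
Reactants: 32 (4S,5E,8S,10S)-13-acetoxy-8-[(2Z)-4-(TBSO)-3-methylbut-2-enoyloxy]-3-oxo-1,4-epoxygermacra-1,5,7(11)-trien-12,6-olide
Product: 33 CNP0269057.1
Conditions: HF·pyridine, pyridine, THF, 0 °C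
Reagents that add atoms: none
Why: Buffered fluoride desilylation frees the primary alcohol without the base that would trigger lactonisation of the Z-gamma-hydroxy enoate or loss of the allylic acetate.

Compound list
1 | methyl 4,4-dimethoxy-3-oxobutanoate | COC(=O)CC(=O)C(OC)OC | starting material
2 | 1,3-dichloroacetone | ClCC(=O)CCl | starting material
3 | methyl 4-(chloromethyl)-2-(dimethoxymethyl)furan-3-carboxylate | COC(=O)c1c(CCl)coc1C(OC)OC | intermediate
4 | lithium 2-(dimethoxymethyl)-4-(hydroxymethyl)furan-3-carboxylate | [Li+].[O-]C(=O)c1c(CO)coc1C(OC)OC | intermediate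
5 | TBS 4-(TBSO-methyl)-2-(dimethoxymethyl)furan-3-carboxylate | CC(C)(C)[Si](C)(C)OCc1coc(C(OC)OC)c1C(=O)O[Si](C)(C)C(C)(C)C | intermediate
6 | 4-(TBSO-methyl)-2-(dimethoxymethyl)furan-3-carboxylic acid | CC(C)(C)[Si](C)(C)OCc1coc(C(OC)OC)c1C(=O)O | intermediate
7 | (R)-(3-methoxy-2-methyl-3-oxopropyl)zinc bromide | COC(=O)[C@@H](C)C[Zn]Br | starting material
8 | 4-(TBSO-methyl)-2-(dimethoxymethyl)furan-3-carbonyl chloride | CC(C)(C)[Si](C)(C)OCc1coc(C(OC)OC)c1C(Cl)=O | intermediate
9 | methyl (2S)-4-[4-(TBSO-methyl)-2-(dimethoxymethyl)furan-3-yl]-2-methyl-4-oxobutanoate | COC(=O)[C@@H](C)CC(=O)c1c(CO[Si](C)(C)C(C)(C)C)coc1C(OC)OC | intermediate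
10 | methyl (2S,4S)-4-[4-(TBSO-methyl)-2-(dimethoxymethyl)furan-3-yl]-4-hydroxy-2-methylbutanoate | COC(=O)[C@@H](C)C[C@@H](c1c(CO[Si](C)(C)C(C)(C)C)coc1C(OC)OC)O | intermediate
11 | (3S,5S)-5-[4-(TBSO-methyl)-2-(dimethoxymethyl)furan-3-yl]-3-methyloxolan-2-one (cis) | O=C1[C@@H](C)C[C@@H](c2c(CO[Si](C)(C)C(C)(C)C)coc2C(OC)OC)O1 | intermediate
12 | lithium (2S,4S)-4-[4-(TBSO-methyl)-2-(dimethoxymethyl)furan-3-yl]-4-hydroxy-2-methylbutanoate | [Li+].[O-]C(=O)[C@@H](C)C[C@@H](c1c(CO[Si](C)(C)C(C)(C)C)coc1C(OC)OC)O | intermediate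
13 | TBS (2S,4S)-4-(TBSO)-4-[4-(TBSO-methyl)-2-(dimethoxymethyl)furan-3-yl]-2-methylbutanoate | CC(C)(C)[Si](C)(C)OC(=O)[C@@H](C)C[C@@H](c1c(CO[Si](C)(C)C(C)(C)C)coc1C(OC)OC)O[Si](C)(C)C(C)(C)C | intermediate
14 | (2S,4S)-4-(TBSO)-4-[4-(TBSO-methyl)-2-(dimethoxymethyl)furan-3-yl]-2-methylbutanoic acid | OC(=O)[C@@H](C)C[C@@H](c1c(CO[Si](C)(C)C(C)(C)C)coc1C(OC)OC)O[Si](C)(C)C(C)(C)C | intermediate
15 | (2S,4S)-4-(TBSO)-4-[4-(TBSO-methyl)-2-formylfuran-3-yl]-2-methylbutanoic acid | OC(=O)[C@@H](C)C[C@@H](c1c(CO[Si](C)(C)C(C)(C)C)coc1C=O)O[Si](C)(C)C(C)(C)C | intermediate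
16 | ethyl 2-[bis(2,2,2-trifluoroethoxy)phosphoryl]propanoate | CCOC(=O)C(C)P(=O)(OCC(F)(F)F)OCC(F)(F)F | starting material
17 | (2S,4S)-4-(TBSO)-4-{4-(TBSO-methyl)-2-[(1Z)-3-ethoxy-2-methyl-3-oxoprop-1-en-1-yl]furan-3-yl}-2-methylbutanoic acid | OC(=O)[C@@H](C)C[C@@H](c1c(CO[Si](C)(C)C(C)(C)C)coc1/C=C(/C)C(=O)OCC)O[Si](C)(C)C(C)(C)C | intermediate
18 | (2S,4S)-4-(TBSO)-4-{4-(TBSO-methyl)-2-[(1Z)-4-chloro-2-methyl-3-oxobut-1-en-1-yl]furan-3-yl}-2-methylbutanoic acid | OC(=O)[C@@H](C)C[C@@H](c1c(CO[Si](C)(C)C(C)(C)C)coc1/C=C(/C)C(=O)CCl)O[Si](C)(C)C(C)(C)C | intermediate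
19 | pentafluorophenyl ester of 18 | O=C(Oc1c(F)c(F)c(F)c(F)c1F)[C@@H](C)C[C@@H](c1c(CO[Si](C)(C)C(C)(C)C)coc1/C=C(/C)C(=O)CCl)O[Si](C)(C)C(C)(C)C | intermediate
20 | pentafluorophenyl ester carrying the (1Z)-2-methyl-3-oxo-4-sulfanylbut-1-enyl chain | O=C(Oc1c(F)c(F)c(F)c(F)c1F)[C@@H](C)C[C@@H](c1c(CO[Si](C)(C)C(C)(C)C)coc1/C=C(/C)C(=O)CS)O[Si](C)(C)C(C)(C)C | intermediate
21 | furan-fused eleven-membered thiolactone (4Z,8S,10S), sulfur between C1 and C2 | O=C1[C@@H](C)C[C@@H](c2c(CO[Si](C)(C)C(C)(C)C)coc2/C=C(/C)C(=O)CS1)O[Si](C)(C)C(C)(C)C | intermediate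
22 | eleven-membered thiolactone with 6-hydroxy-12,6-butenolide (4Z,8S,10S, C6 epimers) | O=C1[C@@H](C)C[C@@H](C2=C(CO[Si](C)(C)C(C)(C)C)C(=O)OC2(O)/C=C(/C)C(=O)CS1)O[Si](C)(C)C(C)(C)C | intermediate
23 | (4Z,8S,10S)-8,13-bis(TBSO)-6-hydroxy-1,3-dioxogermacra-4,7(11)-dien-12,6-olide | O=C1[C@@H](C)C[C@@H](C2=C(CO[Si](C)(C)C(C)(C)C)C(=O)OC2(O)/C=C(/C)C(=O)C1)O[Si](C)(C)C(C)(C)C | intermediate
24 | (4S,8S,10S)-8,13-bis(TBSO)-6-hydroxy-3-oxo-1,4-epoxygermacra-1,7(11)-dien-12,6-olide | CC(C)(C)[Si](C)(C)OCC1=C2C(O)(C[C@]3(C)OC(=CC3=O)[C@@H](C)C[C@@H]2O[Si](C)(C)C(C)(C)C)OC1=O | intermediate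
25 | (4S,5E,8S,10S)-8,13-bis(TBSO)-3-oxo-1,4-epoxygermacra-1,5,7(11)-trien-12,6-olide | CC(C)(C)[Si](C)(C)OCC1=C2/C(=C\[C@]3(C)OC(=CC3=O)[C@@H](C)C[C@@H]2O[Si](C)(C)C(C)(C)C)OC1=O | intermediate
26 | (4S,5E,8S,10S)-8,13-dihydroxy-3-oxo-1,4-epoxygermacra-1,5,7(11)-trien-12,6-olide | OCC1=C2/C(=C\[C@]3(C)OC(=CC3=O)[C@@H](C)C[C@@H]2O)OC1=O | intermediate
27 | (4S,5E,8S,10S)-13-acetoxy-8-hydroxy-3-oxo-1,4-epoxygermacra-1,5,7(11)-trien-12,6-olide | CC(=O)OCC1=C2/C(=C\[C@]3(C)OC(=CC3=O)[C@@H](C)C[C@@H]2O)OC1=O | intermediate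
28 | 4-methylfuran-2(5H)-one | CC1=CC(=O)OC1 | starting material
29 | lithium (2Z)-4-hydroxy-3-methylbut-2-enoate | [Li+].[O-]C(=O)/C=C(/C)CO | intermediate
30 | TBS (2Z)-4-(TBSO)-3-methylbut-2-enoate | CC(C)(C)[Si](C)(C)OC(=O)/C=C(/C)CO[Si](C)(C)C(C)(C)C | intermediate
31 | (2Z)-4-(TBSO)-3-methylbut-2-enoic acid | OC(=O)/C=C(/C)CO[Si](C)(C)C(C)(C)C | intermediate
32 | (4S,5E,8S,10S)-13-acetoxy-8-[(2Z)-4-(TBSO)-3-methylbut-2-enoyloxy]-3-oxo-1,4-epoxygermacra-1,5,7(11)-trien-12,6-olide | CC(=O)OCC1=C2/C(=C\[C@]3(C)OC(=CC3=O)[C@@H](C)C[C@@H]2OC(=O)/C=C(/C)CO[Si](C)(C)C(C)(C)C)OC1=O | intermediate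
33 | CNP0269057.1, (4S,5E,8S,10S)-13-acetoxy-8-[(2Z)-4-hydroxy-3-methylbut-2-enoyloxy]-3-oxo-1,4-epoxygermacra-1,5,7(11)-trien-12,6-olide | CC(=O)OCC1=C2/C(=C\[C@]3(C)OC(=CC3=O)[C@@H](C)C[C@@H]2OC(=O)/C=C(/C)CO)OC1=O | target

Total step count: 17. Longest linear sequence: 16 (steps 1–14, 16, 17).

Steps most likely to fail

Step 12. Several processes can compete here:
- conjugate addition of the phosphine to the cis-enedione;
- 6-endo closure at C5;
- poor facial selectivity at C4;
- epimerisation at C10 during the warm basic phase.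

The fallback separates the two bond formations and uses only known reaction types. It sets out from 21 and returns at 25. The sulfide contraction (PPh3, LiBr, Et3N, MeCN) is run on 21, where no electrophilic alkene is present, to give the furan-fused ten-membered 1,3-diketone F1. Photooxygenation as in step 11 then gives 23, which is isolated. Camphorsulfonic acid in CH2Cl2 closes it to 24. Under acid the tertiary C4 carries the positive charge of the protonated C6 enone, and the C4 epimers can equilibrate. Ac2O/Et3N then dehydrates 24 to 25.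

Step 10. Oligomerisation, capping of both termini by hydrosulfide, or thiolate-catalysed Z to E isomerisation of the enone can defeat the double stitching. The fallback installs sulfur first and closes the ring by acyl activation. It sets out from 18 and returns at 21. Potassium thioacetate in DMF converts 18 into the S-acetyl sulfanyl ketone acid F2. Hydrazine acetate removes the S-acetyl group to give the sulfanyl ketone acid F3. This is cyclised by slow addition to 2-methyl-6-nitrobenzoic anhydride/DMAP at high dilution (macrothiolactonisation) to give 21.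

Step 11. Singlet oxygen may add across the exocyclic diene C7=C6–C5=C4 or oxidise sulfur, and the endoperoxide may fragment in other ways. The fallback replaces the cycloaddition by a polar two-stage oxidation. It sets out from 21 and returns at 22. NBS and NaHCO3 in aqueous acetone open the furan to the macrocyclic (Z)-4-oxo-enal F4. Pinnick oxidation (NaClO2, NaH2PO4, 2-methylbut-2-ene) converts its aldehyde into the acid, which closes to the hydroxybutenolide 22.

Further compounds
F1 | step 12 | furan-fused ten-membered (4Z,8S,10S)-1,3-diketone (21 without sulfur) | O=C1[C@@H](C)C[C@@H](c2c(CO[Si](C)(C)C(C)(C)C)coc2/C=C(/C)C(=O)C1)O[Si](C)(C)C(C)(C)C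
F2 | step 10 | (2S,4S)-4-(TBSO)-4-{4-(TBSO-methyl)-2-[(1Z)-4-(acetylsulfanyl)-2-methyl-3-oxobut-1-en-1-yl]furan-3-yl}-2-methylbutanoic acid | OC(=O)[C@@H](C)C[C@@H](c1c(CO[Si](C)(C)C(C)(C)C)coc1/C=C(/C)C(=O)CSC(C)=O)O[Si](C)(C)C(C)(C)C
F3 | step 10 | (2S,4S)-4-(TBSO)-4-{4-(TBSO-methyl)-2-[(1Z)-2-methyl-3-oxo-4-sulfanylbut-1-en-1-yl]furan-3-yl}-2-methylbutanoic acid | OC(=O)[C@@H](C)C[C@@H](c1c(CO[Si](C)(C)C(C)(C)C)coc1/C=C(/C)C(=O)CS)O[Si](C)(C)C(C)(C)C
F4 | step 11 | eleven-membered thiolactone with opened furan: C6 ketone and C12 aldehyde cis on C7=C11 (4Z,8S,10S) | O=C1[C@@H](C)C[C@@H](/C(=C(/C=O)CO[Si](C)(C)C(C)(C)C)C(=O)/C=C(/C)C(=O)CS1)O[Si](C)(C)C(C)(C)C
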